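**Retrosynthetic overview**

- The route rests on ring A (C4a–C8a): a benzoyl ring with oxygens at C7 and C8a and the geranyl group at C6 next to the C7 oxygen. C8a–C8–C7–C6 map onto C1–C4 of a γ-geranylated acetoacetate, and C5, C4a and C4 onto methyl propiolate.
- Ring A is made first, by [4+2] cycloaddition and aromatisation of the geranylated 1-methoxy-1,3-bis(trimethylsilyloxy)diene with methyl propiolate (bonds C6–C5 and C8a–C4a).
- Ring C follows: Claisen condensation on the ring A ester gives the C4–C3 unit, a formyl equivalent inserts C2 between the C8a phenol and C3, and conjugate reduction gives the allyl 4-oxochroman-3-carboxylate.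
- Ring B comes in intact from 4-bromo-3-methoxyphenol through an aryllead triacetate, which arylates C3.
- The (3S) centre is set last by palladium-catalysed decarboxylative asymmetric protonation, followed by buffered desilylation.

Key step: step 4

Remarks on the chemistry:
- Positions are given in chromanone numbering (O1, C2, C3, C4, C4a, C5–C8, C8a; ring B primed), also for ring A precursors.
- Assumption: the (R)-configured PHOX ligand with Meldrum's acid is taken to favour the (3S) ketone. The sense of induction depends on ligand and proton donor, so the enantiomeric ligand is used if a trial shows the opposite sense.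
- Assumption: enol ether 5 is drawn as the (2E) isomer and enaminone 13 as the (E) isomer; neither geometry matters for the next step. The two ring stereocentres of cycloadduct 8 are left unspecified because both are destroyed on aromatisation.

**Route**

Step 1
Reactants: 1 methyl acetoacetate; 2 geranyl bromide
Product: 4 methyl (6E)-7,11-dimethyl-3-oxododeca-6,10-dienoate, via acetoacetate dianion 3 (not isolated)
Conditions: NaH, THF, 0 °C; n-BuLi, 0 °C; 2, 0 °C to rt; aq. HCl work-up
Reagents that add atoms: none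
Why: Weiler dianion alkylation, in which the more basic γ-carbanion displaces the primary allylic bromide by SN2 and leaves the (E)-alkene untouched.

Step 2
Reactants: 4 methyl (6E)-7,11-dimethyl-3-oxododeca-6,10-dienoate
Product: 5 methyl (2E,6E)-7,11-dimethyl-3-(trimethylsilyloxy)dodeca-2,6,10-trienoate
Conditions: TMSCl, Et3N, hexane, rt; filtration
Reagents that add atoms: chlorotrimethylsilane, C[Si](C)(C)Cl
Why: Silyl enol ether formation from the readily enolised β-ketoester masks the ketone and leaves the γ-CH2 as the only acidic site for the next step.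

Step 3
Reactants: 5 methyl (2E,6E)-7,11-dimethyl-3-(trimethylsilyloxy)dodeca-2,6,10-trienoate
Product: 6 (1Z,3Z,6E)-1-methoxy-7,11-dimethyl-1,3-bis(trimethylsilyloxy)dodeca-1,3,6,10-tetraene
Conditions: LiN(i-Pr)2, THF, −78 °C; TMSCl, −78 °C to rt; hexane, filtration under argon, used crude
Reagents that add atoms: chlorotrimethylsilane, C[Si](C)(C)Cl
Why: Kinetic γ-deprotonation of the β-silyloxy enoate and O-silylation of the extended enolate give the Chan-type diene, and the bulky C3 silyloxy group should place the geranyl methylene on the outer (Z) position of C3=C4 that cycloaddition needs.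

Step 4
Reactants: 6 (1Z,3Z,6E)-1-methoxy-7,11-dimethyl-1,3-bis(trimethylsilyloxy)dodeca-1,3,6,10-tetraene; 7 methyl propiolate
Product: 10 methyl 5-[(2E)-3,7-dimethylocta-2,6-dienyl]-2,4-dihydroxybenzoate, via cyclohexadiene cycloadduct 8 (not isolated), via bis(trimethylsilyl) ether 9 (not isolated)
Conditions: 7 (2 equiv), toluene, 80–110 °C, sealed tube; then 1 M HCl, THF, 0 °C
Reagents that add atoms: none
Why: The electron-rich diene (largest HOMO coefficient at C4, the geranyl-bearing terminus) and the electron-poor ynoate (largest LUMO coefficient at the β-carbon) should combine in a strongly asynchronous [4+2] cycloaddition, a Diels–Alder reaction of the Danishefsky–Chan diene class with acetylenic esters, and a stepwise Mukaiyama–Michael addition followed by ring closure would give the same constitution. Ring A is closed intermolecularly by formation of C6–C5 (diene C4 to alkyne β-carbon) and C8a–C4a (ketene acetal carbon to alkyne α-carbon), giving cyclohexa-1,4-diene 8. 1,4-Elimination of methanol from the ketal carbon and the geranyl-bearing sp3 carbon aromatises the ring to 9, and dilute acid removes both trimethylsilyl groups. The two sp3 centres of 8 are destroyed, so no stereocentre has to be controlled. The step needs regioselectivity, secured by the matched polarisation just described, and chemoselectivity, secured because the unactivated trisubstituted alkenes of the geranyl chain are neither dienes nor dienophiles under thermal conditions free of Lewis acid. The C8a hydroxyl emerges hydrogen-bonded to the ester and is thereby differentiated from the C7 hydroxyl.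

Step 5
Reactants: 10 methyl 5-[(2E)-3,7-dimethylocta-2,6-dienyl]-2,4-dihydroxybenzoate
Product: 11 methyl 5-[(2E)-3,7-dimethylocta-2,6-dienyl]-2-hydroxy-4-(triisopropylsilyloxy)benzoate
Conditions: TIPSCl (1.05 equiv), imidazole, DMF, 0 °C to rt
Reagents that add atoms: chlorotriisopropylsilane, CC(C)[Si](Cl)(C(C)C)C(C)C
Why: Selective phenol silylation, since the C7 hydroxyl is free and the more acidic while the C8a hydroxyl is held in a hydrogen bond to the ester carbonyl.

Step 6
Reactants: 11 methyl 5-[(2E)-3,7-dimethylocta-2,6-dienyl]-2-hydroxy-4-(triisopropylsilyloxy)benzoate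
Product: 12 allyl 3-{5-[(2E)-3,7-dimethylocta-2,6-dienyl]-2-hydroxy-4-(triisopropylsilyloxy)phenyl}-3-oxopropanoate
Conditions: allyl acetate, LiN(SiMe3)2 (excess), THF, −78 °C; add 11, −78 to −10 °C; cold 1 M HCl
Reagents that add atoms: allyl acetate, CC(=O)OCC=C
Why: Crossed Claisen condensation in which excess lithium enolate of allyl acetate acylates on the methyl ester of the lithium phenoxide, the product being protected as its dianion from further attack and from ester exchange.

Step 7
Reactants: 12 allyl 3-{5-[(2E)-3,7-dimethylocta-2,6-dienyl]-2-hydroxy-4-(triisopropylsilyloxy)phenyl}-3-oxopropanoate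
Product: 14 allyl 6-[(2E)-3,7-dimethylocta-2,6-dienyl]-4-oxo-7-(triisopropylsilyloxy)-4H-chromene-3-carboxylate, via enaminone 13 (not isolated)
Conditions: Me2NCH(OMe)2, toluene, 60 °C
Reagents that add atoms: N,N-dimethylformamide dimethyl acetal, COC(OC)N(C)C
Why: Condensation of the active methylene with the formamide acetal gives the enaminone, and addition–elimination by the ortho phenol with loss of dimethylamine closes ring C (O1–C2), the standard chromone-3-carboxylate synthesis.

Step 8
Reactants: 14 allyl 6-[(2E)-3,7-dimethylocta-2,6-dienyl]-4-oxo-7-(triisopropylsilyloxy)-4H-chromene-3-carboxylate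
Product: 15 allyl 6-[(2E)-3,7-dimethylocta-2,6-dienyl]-4-oxo-7-(triisopropylsilyloxy)chroman-3-carboxylate (racemic; keto–enol mixture)
Conditions: LiBH(s-Bu)3 (1.1 equiv), THF, −78 °C; AcOH
Reagents that add atoms: none
Why: Conjugate hydride reduction, since C2 is the β-carbon of both the ketone and the ester, so the hindered borohydride adds there and stops at the stabilised β-ketoester enolate without touching the allyl ester or the isolated alkenes.

Step 9
Reactants: 16 4-bromo-3-methoxyphenol
Product: 17 (4-bromo-3-methoxyphenoxy)triisopropylsilane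
Conditions: TIPSCl, imidazole, DMF, rt
Reagents that add atoms: chlorotriisopropylsilane, CC(C)[Si](Cl)(C(C)C)C(C)C
Why: Standard silylation of an unhindered phenol, giving an ether that withstands organolithium, tetravalent lead and palladium chemistry.

Step 10
Reactants: 17 (4-bromo-3-methoxyphenoxy)triisopropylsilane
Product: 19 [2-methoxy-4-(triisopropylsilyloxy)phenyl]boronic acid, via aryllithium 18 (not isolated)
Conditions: n-BuLi, THF, −78 °C; B(OiPr)3, −78 °C to rt; 1 M HCl, 0 °C
Reagents that add atoms: triisopropyl borate, CC(C)OB(OC(C)C)OC(C)C; water, O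
Why: Bromine–lithium exchange is faster than any deprotonation at −78 °C, the para silyloxy group cannot migrate to the lithiated carbon, and borate trapping with hydrolysis gives the boronic acid.

Step 11
Reactants: 19 [2-methoxy-4-(triisopropylsilyloxy)phenyl]boronic acid
Product: 20 [2-methoxy-4-(triisopropylsilyloxy)phenyl]lead triacetate
Conditions: Pb(OAc)4 (0.95 equiv), Hg(OAc)2 (cat.), CHCl3, 40 °C then rt; water wash, Celite filtration, concentration
Reagents that add atoms: lead tetraacetate, CC(=O)O[Pb](OC(C)=O)(OC(C)=O)OC(C)=O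
Why: Mercury-catalysed boron–lead exchange, well established for electron-rich ortho-methoxy arylboronic acids; isolating the aryllead reagent keeps mercury salts and free tetravalent lead acetate away from the geranyl chain in the next step.

Step 12
Reactants: 15 allyl 6-[(2E)-3,7-dimethylocta-2,6-dienyl]-4-oxo-7-(triisopropylsilyloxy)chroman-3-carboxylate; 20 [2-methoxy-4-(triisopropylsilyloxy)phenyl]lead triacetate
Product: 21 allyl 6-[(2E)-3,7-dimethylocta-2,6-dienyl]-3-[2-methoxy-4-(triisopropylsilyloxy)phenyl]-4-oxo-7-(triisopropylsilyloxy)chroman-3-carboxylate (racemic)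
Conditions: pyridine (3.5 equiv), CHCl3, 40 °C
Reagents that add atoms: none
Why: Pinhey arylation, in which the β-ketoester enolate binds to tetravalent lead and the aryl group is passed to C3 by ligand coupling, forming the quaternary centre and divalent lead.

Step 13
Reactants: 21 allyl 6-[(2E)-3,7-dimethylocta-2,6-dienyl]-3-[2-methoxy-4-(triisopropylsilyloxy)phenyl]-4-oxo-7-(triisopropylsilyloxy)chroman-3-carboxylate
Product: 22 (3S)-6-[(2E)-3,7-dimethylocta-2,6-dienyl]-3-[2-methoxy-4-(triisopropylsilyloxy)phenyl]-7-(triisopropylsilyloxy)chroman-4-one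
Conditions: Pd2(dba)3 (cat.), (R)-(CF3)3-t-BuPHOX (cat.), Meldrum's acid (2.5 equiv), THF, rt
Reagents that add atoms: none
Why: Palladium-catalysed decarboxylative asymmetric protonation (ionisation of the allyl ester by zerovalent palladium, loss of CO2, then protonation of the PHOX-bound palladium enolate by Meldrum's acid, which also traps the allyl group), with the (3S) centre set by the ligand-controlled face of proton delivery in a non-basic medium.

Step 14
Reactants: 22 (3S)-6-[(2E)-3,7-dimethylocta-2,6-dienyl]-3-[2-methoxy-4-(triisopropylsilyloxy)phenyl]-7-(triisopropylsilyloxy)chroman-4-one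
Product: 23 (3S)-6-[(2E)-3,7-dimethylocta-2,6-dienyl]-7-hydroxy-3-(4-hydroxy-2-methoxyphenyl)chroman-4-one
Conditions: Bu4NF (2.4 equiv), AcOH (3 equiv), THF, 0 °C
Reagents that add atoms: none
Why: Fluoride cleavage of both aryl silyl ethers, with acetic acid buffering so that the α-aryl ketone is not enolised and the C3 configuration should be retained.

**Compound list**

1 | methyl acetoacetate | COC(=O)CC(C)=O | starting material
2 | geranyl bromide, (2E)-1-bromo-3,7-dimethylocta-2,6-diene | CC(C)=CCC/C(C)=C/CBr | starting material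
3 | sodium lithium dianion of methyl acetoacetate | [Na+].[Li+].[CH2-]C(=O)[CH-]C(=O)OC | intermediate
4 | methyl (6E)-7,11-dimethyl-3-oxododeca-6,10-dienoate | COC(=O)CC(=O)CC/C=C(\C)CCC=C(C)C | intermediate
5 | methyl (2E,6E)-7,11-dimethyl-3-(trimethylsilyloxy)dodeca-2,6,10-trienoate | COC(=O)/C=C(/O[Si](C)(C)C)CC/C=C(\C)CCC=C(C)C | intermediate
6 | (1Z,3Z,6E)-1-methoxy-7,11-dimethyl-1,3-bis(trimethylsilyloxy)dodeca-1,3,6,10-tetraene (1-methoxy-1,3-bis(trimethylsilyloxy)-4-geranylbuta-1,3-diene) | CO/C(O[Si](C)(C)C)=C/C(O[Si](C)(C)C)=C/C/C=C(\C)CCC=C(C)C | intermediate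
7 | methyl propiolate | C#CC(=O)OC | starting material
8 | methyl 3-[(2E)-3,7-dimethylocta-2,6-dienyl]-6-methoxy-4,6-bis(trimethylsilyloxy)cyclohexa-1,4-diene-1-carboxylate (racemic, ring stereocentres unspecified) | COC(=O)C1=CC(C/C=C(\C)CCC=C(C)C)C(O[Si](C)(C)C)=CC1(OC)O[Si](C)(C)C | intermediate
9 | methyl 5-[(2E)-3,7-dimethylocta-2,6-dienyl]-2,4-bis(trimethylsilyloxy)benzoate | COC(=O)c1cc(C/C=C(\C)CCC=C(C)C)c(O[Si](C)(C)C)cc1O[Si](C)(C)C | intermediate
10 | methyl 5-[(2E)-3,7-dimethylocta-2,6-dienyl]-2,4-dihydroxybenzoate (methyl 5-geranyl-2,4-dihydroxybenzoate) | COC(=O)c1cc(C/C=C(\C)CCC=C(C)C)c(O)cc1O | intermediate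
11 | methyl 5-[(2E)-3,7-dimethylocta-2,6-dienyl]-2-hydroxy-4-(triisopropylsilyloxy)benzoate | COC(=O)c1cc(C/C=C(\C)CCC=C(C)C)c(O[Si](C(C)C)(C(C)C)C(C)C)cc1O | intermediate
12 | allyl 3-{5-[(2E)-3,7-dimethylocta-2,6-dienyl]-2-hydroxy-4-(triisopropylsilyloxy)phenyl}-3-oxopropanoate | C=CCOC(=O)CC(=O)c1cc(C/C=C(\C)CCC=C(C)C)c(O[Si](C(C)C)(C(C)C)C(C)C)cc1O | intermediate
13 | allyl (2E)-3-(dimethylamino)-2-{5-[(2E)-3,7-dimethylocta-2,6-dienyl]-2-hydroxy-4-(triisopropylsilyloxy)benzoyl}prop-2-enoate | C=CCOC(=O)/C(=C/N(C)C)C(=O)c1cc(C/C=C(\C)CCC=C(C)C)c(O[Si](C(C)C)(C(C)C)C(C)C)cc1O | intermediate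
14 | allyl 6-[(2E)-3,7-dimethylocta-2,6-dienyl]-4-oxo-7-(triisopropylsilyloxy)-4H-chromene-3-carboxylate | C=CCOC(=O)C1=COc2cc(O[Si](C(C)C)(C(C)C)C(C)C)c(C/C=C(\C)CCC=C(C)C)cc2C1=O | intermediate
15 | allyl 6-[(2E)-3,7-dimethylocta-2,6-dienyl]-4-oxo-7-(triisopropylsilyloxy)chroman-3-carboxylate (racemic) | C=CCOC(=O)C1COc2cc(O[Si](C(C)C)(C(C)C)C(C)C)c(C/C=C(\C)CCC=C(C)C)cc2C1=O | intermediate
16 | 4-bromo-3-methoxyphenol | COc1cc(O)ccc1Br | starting material
17 | (4-bromo-3-methoxyphenoxy)triisopropylsilane | COc1cc(O[Si](C(C)C)(C(C)C)C(C)C)ccc1Br | intermediate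
18 | [2-methoxy-4-(triisopropylsilyloxy)phenyl]lithium | [Li]c1ccc(O[Si](C(C)C)(C(C)C)C(C)C)cc1OC | intermediate
19 | [2-methoxy-4-(triisopropylsilyloxy)phenyl]boronic acid | COc1cc(O[Si](C(C)C)(C(C)C)C(C)C)ccc1B(O)O | intermediate
20 | [2-methoxy-4-(triisopropylsilyloxy)phenyl]lead triacetate | COc1cc(O[Si](C(C)C)(C(C)C)C(C)C)ccc1[Pb](OC(C)=O)(OC(C)=O)OC(C)=O | intermediate
21 | allyl 6-[(2E)-3,7-dimethylocta-2,6-dienyl]-3-[2-methoxy-4-(triisopropylsilyloxy)phenyl]-4-oxo-7-(triisopropylsilyloxy)chroman-3-carboxylate (racemic) | C=CCOC(=O)C1(c2ccc(O[Si](C(C)C)(C(C)C)C(C)C)cc2OC)COc2cc(O[Si](C(C)C)(C(C)C)C(C)C)c(C/C=C(\C)CCC=C(C)C)cc2C1=O | intermediate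
22 | (3S)-6-[(2E)-3,7-dimethylocta-2,6-dienyl]-3-[2-methoxy-4-(triisopropylsilyloxy)phenyl]-7-(triisopropylsilyloxy)chroman-4-one | COc1cc(O[Si](C(C)C)(C(C)C)C(C)C)ccc1[C@H]1COc2cc(O[Si](C(C)C)(C(C)C)C(C)C)c(C/C=C(\C)CCC=C(C)C)cc2C1=O | intermediate
23 | (3S)-6-[(2E)-3,7-dimethylocta-2,6-dienyl]-7-hydroxy-3-(4-hydroxy-2-methoxyphenyl)chroman-4-one | COc1cc(O)ccc1[C@H]1COc2cc(O)c(C/C=C(\C)CCC=C(C)C)cc2C1=O | target

**Step count**

Total: 14 steps. Longest linear sequence: 11 steps (steps 1–8 and 12–14); the ring B branch is steps 9–11.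

**Steps most likely to fail**

Step 4. The terminally substituted diene may add too slowly, so that silyl transfer or hydrolysis back to ketoester 4, or open-chain Michael adducts that do not close, take over. The fallback gives up the de novo ring and sets out from geranyl bromide 2, joined to a preformed arene. Commercial methyl 5-bromo-2,4-dihydroxybenzoate (COC(=O)c1cc(Br)c(O)cc1O) would be protected with MOMCl and NaH in DMF as methyl 5-bromo-2,4-bis(methoxymethoxy)benzoate F1. Miyaura borylation (B2pin2, PdCl2(dppf), KOAc, dioxane, 90 °C) should give methyl 2,4-bis(methoxymethoxy)-5-(4,4,5,5-tetramethyl-1,3,2-dioxaborolan-2-yl)benzoate F2. Suzuki–Miyaura allyl–aryl coupling of F2 with 2 (Pd(PPh3)4, K2CO3, aqueous THF, 60 °C), with bond formation at the less substituted allyl terminus, should give methyl 5-[(2E)-3,7-dimethylocta-2,6-dienyl]-2,4-bis(methoxymethoxy)benzoate F3. Dilute HCl in MeOH at 40 °C would remove both acetals and return the route at 10.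

Step 6. The ester, deactivated by the ortho phenoxide, may resist acylation while the allyl acetate enolate self-condenses, or the product may lactonise to a 4-hydroxycoumarin. The fallback sets out from 11. Phosphine-catalysed oxa-Michael addition of the C8a phenol to allyl acrylate (PMe3 cat., MeCN, rt to 40 °C) should give methyl 2-(3-allyloxy-3-oxopropoxy)-5-[(2E)-3,7-dimethylocta-2,6-dienyl]-4-(triisopropylsilyloxy)benzoate F4. Dieckmann closure (LiN(SiMe3)2, 2.2 equiv, THF, −78 to 0 °C, conditions chosen to limit retro-oxa-Michael cleavage and ester exchange) then forms C3–C4. This returns the route at 15 and bypasses steps 7 and 8.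

Step 13. Facial discrimination in the protonation of the palladium enolate may be poor, because ring B carries only one ortho substituent. The fallback sets out from 21. Non-asymmetric decarboxylation (Pd(PPh3)4, HCO2H, Et3N, THF) should give racemic 6-[(2E)-3,7-dimethylocta-2,6-dienyl]-3-[2-methoxy-4-(triisopropylsilyloxy)phenyl]-7-(triisopropylsilyloxy)chroman-4-one F5. Asymmetric transfer hydrogenation with dynamic kinetic resolution (RuCl(p-cymene)[(S,S)-TsDPEN], HCO2H/Et3N; the ligand enantiomer expected from the usual sense for aryl ketones, to be confirmed) should give (3S,4S)-6-[(2E)-3,7-dimethylocta-2,6-dienyl]-3-[2-methoxy-4-(triisopropylsilyloxy)phenyl]-7-(triisopropylsilyloxy)chroman-4-ol F6, the cis alcohol. Oxidation with Dess–Martin periodinane buffered by NaHCO3 (CH2Cl2, 0 °C) returns the route at 22.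

**Further compounds**

F1 | step 4 | methyl 5-bromo-2,4-bis(methoxymethoxy)benzoate | COCOc1cc(OCOC)c(Br)cc1C(=O)OC
F2 | step 4 | methyl 2,4-bis(methoxymethoxy)-5-(4,4,5,5-tetramethyl-1,3,2-dioxaborolan-2-yl)benzoate | COCOc1cc(OCOC)c(B2OC(C)(C)C(C)(C)O2)cc1C(=O)OC
F3 | step 4 | methyl 5-[(2E)-3,7-dimethylocta-2,6-dienyl]-2,4-bis(methoxymethoxy)benzoate | COCOc1cc(OCOC)c(C/C=C(\C)CCC=C(C)C)cc1C(=O)OC
F4 | step 6 | methyl 2-(3-allyloxy-3-oxopropoxy)-5-[(2E)-3,7-dimethylocta-2,6-dienyl]-4-(triisopropylsilyloxy)benzoate | C=CCOC(=O)CCOc1cc(O[Si](C(C)C)(C(C)C)C(C)C)c(C/C=C(\C)CCC=C(C)C)cc1C(=O)OC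
F5 | step 13 | racemic 6-[(2E)-3,7-dimethylocta-2,6-dienyl]-3-[2-methoxy-4-(triisopropylsilyloxy)phenyl]-7-(triisopropylsilyloxy)chroman-4-one | COc1cc(O[Si](C(C)C)(C(C)C)C(C)C)ccc1C1COc2cc(O[Si](C(C)C)(C(C)C)C(C)C)c(C/C=C(\C)CCC=C(C)C)cc2C1=O
F6 | step 13 | (3S,4S)-6-[(2E)-3,7-dimethylocta-2,6-dienyl]-3-[2-methoxy-4-(triisopropylsilyloxy)phenyl]-7-(triisopropylsilyloxy)chroman-4-ol | COc1cc(O[Si](C(C)C)(C(C)C)C(C)C)ccc1[C@H]1COc2cc(O[Si](C(C)C)(C(C)C)C(C)C)c(C/C=C(\C)CCC=C(C)C)cc2[C@H]1O
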